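Everything rests on cutting ring A at C5–C10 and C1–C2. The feature exploited is the quaternary C10 of ring A. It carries C20, lies between C1H2 and the C5 methine, and has the C3 oxygen para to it. This is the imprint of a 2-substituted acrolein (C1=C10–C20) and a 2-siloxy diene (C2–C5). One catalytic asymmetric Diels–Alder reaction unites two halves of comparable size, closes ring A and sets C10 and C5. It leaves a C3=C4 enol ether for the later C3-OH/C4-OAc pair. Its precursor is the enantiopure bicyclo[3.2.1]octane keto ester (rings C/D, C7 ester, C15 ketone) with the acrolein exo on C9.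

Key step: step 13

Remark: atom labels follow ent-kaurane numbering (ring A = C1–C5, C10; ring C = C8, C9, C11–C14; ring D = C8, C13–C16; C7 lactone C=O, C20 lactone OCH2, C6 formyl carbon, C17 methylene).
Assumption: the sense of induction of the two chiral catalysts (steps 1 and 13) is taken from the accepted transition-state models; both catalysts are available in either mirror-image or pseudo-enantiomeric form.

Step 1
Reactants: 1 methyl 2-oxocyclopentane-1-carboxylate; 2 acrolein
Product: 4 methyl (S)-1-(3,3-dimethoxypropyl)-2-oxocyclopentane-1-carboxylate, via Michael aldehyde 3 (not isolated)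
Conditions: 6'-hydroxy-9-O-aryl cinchona catalyst (quinine series, 10 mol %), CH2Cl2, −25 °C; then HC(OMe)3, p-TsOH (20 mol %), MeOH, 23 °C
Reagents that add atoms: trimethyl orthoformate, COC(OC)OC
Why: Base/hydrogen-bond catalysed Michael addition of the cyclic β-keto ester to acrolein, in which the chiral ion pair covers one enolate face and so sets quaternary C8, followed by acetalisation that masks the aldol-prone aldehyde before isolation.

Step 2
Reactants: 4 methyl (S)-1-(3,3-dimethoxypropyl)-2-oxocyclopentane-1-carboxylate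
Product: 6 methyl (R)-2-oxo-1-(3-oxopropyl)cyclopent-3-ene-1-carboxylate, via acetal enone 5 (not isolated)
Conditions: LiHMDS, THF, −78 °C; PhS(Cl)=N-t-Bu, −78 °C; then 1 M HCl, THF, 23 °C
Reagents that add atoms: water, O
Why: C16 is the only enolisable position, so its lithium enolate is captured at sulfur and loses the sulfenamide by syn elimination (one-pot ketone dehydrogenation) to give the C16=C13 enone, and the acidic work-up hydrolyses the acetal; C8 is untouched and only its CIP descriptor changes.

Step 3
Reactants: 6 methyl (R)-2-oxo-1-(3-oxopropyl)cyclopent-3-ene-1-carboxylate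
Product: 7 methyl (1R,5R)-4,7-dioxobicyclo[3.2.1]octane-1-carboxylate
Conditions: 3-benzyl-5-(2-hydroxyethyl)-4-methylthiazolium chloride (20 mol %), Et3N, 1,4-dioxane, 80 °C
Reagents that add atoms: none
Why: Intramolecular Stetter reaction in which the carbene turns C12 into an acyl anion equivalent that adds irreversibly to the enone β-carbon C13 and closes six-membered ring C as a 1,4-diketone; the three-carbon tether on C8 can only reach the ring face it stands on, so C8 sets C13.

Step 4
Reactants: 7 methyl (1R,5R)-4,7-dioxobicyclo[3.2.1]octane-1-carboxylate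
Product: 8 methyl (1S,5R)-4,7-dioxobicyclo[3.2.1]oct-2-ene-1-carboxylate
Conditions: IBX, DMSO, 75 °C
Reagents that add atoms: none
Why: IBX dehydrogenation of a ketone through its enol is site-selective here, since only the C12 ketone has a removable C11/C9 hydrogen pair whereas unsaturation next to C15 would require a bridgehead alkene.

Step 5
Reactants: 8 methyl (1S,5R)-4,7-dioxobicyclo[3.2.1]oct-2-ene-1-carboxylate; 9 allyltrimethylsilane
Product: 10 methyl (1S,2R,5R)-2-allyl-4,7-dioxobicyclo[3.2.1]octane-1-carboxylate (allyl exo)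
Conditions: TiCl4, CH2Cl2, −78 °C
Reagents that add atoms: none
Why: Hosomi–Sakurai conjugate allylation in which the slim nucleophile attacks C9 axially from the exo face, on the side of the one-carbon C14 bridge and away from the C15–C16 bridge, which sets C9 with C10 anti to C15 as the target requires.

Step 6
Reactants: 10 methyl (1S,2R,5R)-2-allyl-4,7-dioxobicyclo[3.2.1]octane-1-carboxylate
Product: 11 C12 tosylhydrazone of 10 (1S,2R,5R)
Conditions: TsNHNH2 (1.0 equiv), EtOH, 23–40 °C
Reagents that add atoms: p-toluenesulfonyl hydrazide, Cc1ccc(cc1)S(=O)(=O)NN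
Why: Hydrazone condensation takes place at the accessible C12 cyclohexanone, while the C15 ketone is screened by quaternary C8 and the bridge.

Step 7
Reactants: 11 C12 tosylhydrazone of 10
Product: 13 methyl (1S,2S,5R)-2-allyl-7-oxobicyclo[3.2.1]octane-1-carboxylate, via boryl hydrazide 12 (not isolated)
Conditions: catecholborane, CHCl3, −10 °C; then NaOAc·3H2O, reflux
Reagents that add atoms: none
Why: Tosylhydrazone reduction (Caglioti type), in which hydride transfer to C=N, loss of sulfinate and extrusion of N2 from the diazene turn C12 into CH2 under conditions that spare ketone, ester and terminal alkene.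

Step 8
Reactants: 13 methyl (1S,2S,5R)-2-allyl-7-oxobicyclo[3.2.1]octane-1-carboxylate
Product: 15 methyl (1S,2S,5R)-7-oxo-2-(2-oxoethyl)bicyclo[3.2.1]octane-1-carboxylate, via ozonide 14 (not isolated)
Conditions: O3, CH2Cl2, −78 °C; then Me2S, −78 to 23 °C
Reagents that add atoms: ozone, [O-][O+]=O
Why: Ozonolysis with reductive work-up cleaves the only alkene and leaves the C10H2–C20HO unit without touching a stereocentre.

Step 9
Reactants: 15 methyl (1S,2S,5R)-7-oxo-2-(2-oxoethyl)bicyclo[3.2.1]octane-1-carboxylate
Product: 16 methyl (1S,2S,5R)-7-oxo-2-(3-oxoprop-1-en-2-yl)bicyclo[3.2.1]octane-1-carboxylate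
Conditions: 37 % aq. CH2O, pyrrolidine (10 mol %), propionic acid (10 mol %), i-PrOH, 45 °C
Reagents that add atoms: formaldehyde, C=O
Why: Amine/acid-catalysed Mannich condensation–elimination (α-methylenation through the aldehyde enamine) is selective for the aldehyde over the hindered ketone and adds C1.

Step 10
Reactants: 17 (E)-3-methylpent-2-en-4-yn-1-ol
Product: 18 (E)-3-methylpent-2-en-4-yn-1-yl 4-methoxybenzyl ether
Conditions: NaH (1.05 equiv), PMBCl, Bu4NI (cat.), THF–DMF, 0 to 23 °C
Reagents that add atoms: 4-methoxybenzyl chloride, COc1ccc(CCl)cc1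
Why: Williamson etherification of the alkoxide, which is formed far more readily than the acetylide, leaves the E alkene unchanged.

Step 11
Reactants: 18 (E)-3-methylpent-2-en-4-yn-1-yl 4-methoxybenzyl ether
Product: 19 (E)-5-(4-methoxybenzyloxy)-3-methylpent-3-en-2-one
Conditions: (IPr)AuCl/AgSbF6 (2 mol %), 1,4-dioxane–H2O, 60 °C
Reagents that add atoms: water, O
Why: Gold(I)-catalysed Markovnikov hydration of the terminal alkyne gives the methyl ketone under near-neutral conditions that keep the PMB ether and the E geometry.

Step 12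
Reactants: 19 (E)-5-(4-methoxybenzyloxy)-3-methylpent-3-en-2-one
Product: 20 tert-butyl{[(E)-5-(4-methoxybenzyloxy)-3-methylpenta-1,3-dien-2-yl]oxy}dimethylsilane
Conditions: TBSOTf, Et3N, CH2Cl2, −78 to 0 °C
Reagents that add atoms: tert-butyldimethylsilyl triflate, CC(C)(C)[Si](C)(C)OS(=O)(=O)C(F)(F)F
Why: Soft enolisation and O-silylation at the α'-methyl group gives the cross-conjugated 2-siloxy diene with the C4=C5 bond still E, so that C6 is the outside substituent of the s-cis diene.

Step 13
Reactants: 16 methyl (1S,2S,5R)-7-oxo-2-(3-oxoprop-1-en-2-yl)bicyclo[3.2.1]octane-1-carboxylate; 20 tert-butyl{[(E)-5-(4-methoxybenzyloxy)-3-methylpenta-1,3-dien-2-yl]oxy}dimethylsilane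
Product: 21 Diels–Alder adduct: bicyclic keto ester bearing on C9 the ring-A cyclohexene (quaternary C10 with C20 formyl; C3-OTBS/C4-Me enol ether; C5-CH2OPMB cis to the formyl group; C10 and C5 as in the target)
Conditions: (S)-diphenylprolinol-derived B-(o-tolyl)oxazaborolidine (24 mol %) + Tf2NH (20 mol %), 20 (1.5 equiv), CH2Cl2, −78 to −40 °C
Reagents that add atoms: none
Why: The boron cation binds the formyl oxygen of 16 in its s-trans form and lowers the LUMO, and the diene adds in a concerted but asynchronous [4+2] in which the C2 methylene next to the siloxy carbon bonds early to C1 and C5 closes late onto C10. The closest known reaction type is the oxazaborolidinium-catalysed Diels–Alder reaction of 2-substituted acroleins with 2-silyloxy dienes, which gives cyclohexenes with a formyl-bearing quaternary carbon. Ring A is closed by intermolecular cycloaddition, the two σ-bonds C1–C2 and C5–C10 forming suprafacially on both partners. C10 is set by the catalyst, whose aryl group covers one enal face so that the diene reaches the Si face of C10; in the rotamer with H9 in the enal plane beside the carbonyl oxygen, C8 also lies opposite the incoming diene, so C9 should not oppose the catalyst. C5 follows from the E geometry of C4=C5 together with the formyl-endo orientation, preferred because the bulky bicycle cannot sit under C3-OTBS/C4-Me, and this places C6 cis to C20. Regioselectivity (C3–O para to C10) comes from the siloxy group, supported by the alkyl-substituted C5 terminus. Chemoselectivity rests on the aldehyde being the only carbonyl conjugated to an alkene, while the C15 ketone and C7 ester are buried at quaternary C8.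

Step 14
Reactants: 21 Diels–Alder adduct
Product: 23 spiro-δ-lactone (C20–O–C7) with C15 ketone and intact C3-OTBS enol ether and C6-OPMB, via hydroxy ester 22 (not isolated)
Conditions: NaBH4, CH2Cl2–MeOH, −78 °C; then DBU (20 mol %), PhMe, 50 °C
Reagents that add atoms: none
Why: Chemoselective borohydride reduction of the aldehyde at low temperature (the C15 ketone next to quaternary C8 is slower), then base-catalysed transesterification in which the C20 hydroxyl closes the six-membered lactone on C7, favoured by the two quaternary centres in the chain.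

Step 15
Reactants: 23 spiro-δ-lactone silyl enol ether
Product: 24 C3 enol triflate (C3=C4) of the spiro-lactone
Conditions: CsF, PhNTf2, DME, 23 °C
Reagents that add atoms: N-phenylbis(trifluoromethanesulfonimide), O=S(=O)(N(c1ccccc1)S(=O)(=O)C(F)(F)F)C(F)(F)F
Why: Fluoride-induced desilylation releases the C3 enolate regiospecifically and the triflimide present traps it on oxygen at once (silyl enol ether to enol triflate exchange), so the double-bond position fixed by the cycloaddition is kept and C5 is not disturbed.

Step 16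
Reactants: 24 C3 enol triflate
Product: 25 C3=C4 alkene (4-methylcyclohex-3-ene ring A) spiro-lactone
Conditions: Pd(OAc)2 (10 mol %), PPh3 (20 mol %), HCO2H, Et3N, DMF, 60 °C
Reagents that add atoms: none
Why: Palladium-catalysed formate reduction of an enol triflate (oxidative addition, decarboxylation of formate, C–H reductive elimination) tolerates ketone, lactone and PMB ether.

Step 17
Reactants: 25 C3=C4 alkene spiro-lactone
Product: 28 C16 exo-methylene C15 enone, via Mannich base 26 (not isolated), via methiodide 27 (not isolated)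
Conditions: LiHMDS, THF, −78 °C; CH2=NMe2+ I−, −78 to 0 °C; then MeI, CH2Cl2, 23 °C; then sat. aq. NaHCO3
Reagents that add atoms: dimethylmethyleneiminium iodide, C[N+](C)=C.[I-]
Why: C16 is the only enolisable position of 25, so the Mannich reaction of its enolate, N-methylation and Hofmann-type β-elimination install C17 before any base-sensitive acetate or aldehyde is present.

Step 18
Reactants: 28 C16 exo-methylene C15 enone
Product: 29 C3,C4-epoxide with oxygen on the face of H5, anti to C20 and to the C6 arm
Conditions: m-CPBA, NaHCO3, CH2Cl2, 0 °C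
Reagents that add atoms: m-chloroperoxybenzoic acid, O=C(OO)c1cccc(Cl)c1
Why: Prilezhaev epoxidation picks the electron-rich trisubstituted C3=C4 over the electron-poor enone, and the peracid approaches opposite the axial C20 and the C6 arm, which sets the C3–O configuration.

Step 19
Reactants: 29 C3,C4-epoxide
Product: 30 C3 axial alcohol / C4 axial tertiary acetate (trans-diaxial; OAc syn to C20) with C6-OPMB
Conditions: glacial AcOH, NaOAc, 40 °C
Reagents that add atoms: acetic acid, CC(=O)O
Why: Acid-assisted epoxide opening in which the electronic preference (borderline SN2 at tertiary C4) and the Fürst–Plattner trans-diaxial rule point to the same carbon, so acetate enters C4 with inversion while C3 keeps its oxygen, and the diaxial geometry blocks 1,2-acyl migration.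

Step 20
Reactants: 30 hydroxy acetate PMB ether
Product: 31 C6 primary alcohol (C3-OH and C4-OAc unchanged)
Conditions: DDQ, CH2Cl2–pH 7 buffer, 0 °C
Reagents that add atoms: none
Why: Oxidative PMB cleavage (hydride abstraction by DDQ, hydrolysis of the oxocarbenium ion) is neutral and leaves enone, acetate and lactone alone.

Step 21
Reactants: 31 C6 primary alcohol
Product: 32 CNP0199571.1 (target)
Conditions: TEMPO (20 mol %), PhI(OAc)2, CH2Cl2, 23 °C
Reagents that add atoms: none
Why: Oxoammonium (TEMPO) oxidation prefers the primary C6 alcohol over the axial C3 alcohol next to quaternary C4, and its base-free medium avoids β-elimination of the C4 acetate and epimerisation at C5.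

Compound list
1 | methyl 2-oxocyclopentane-1-carboxylate | COC(=O)C1CCCC1=O | starting material
2 | acrolein | C=CC=O | starting material
3 | methyl (S)-2-oxo-1-(3-oxopropyl)cyclopentane-1-carboxylate | O=C1CCC[C@@]1(CCC=O)C(=O)OC | intermediate
4 | methyl (S)-1-(3,3-dimethoxypropyl)-2-oxocyclopentane-1-carboxylate | O=C1CCC[C@@]1(CCC(OC)OC)C(=O)OC | intermediate
5 | methyl (R)-1-(3,3-dimethoxypropyl)-2-oxocyclopent-3-ene-1-carboxylate | O=C1C=CC[C@@]1(CCC(OC)OC)C(=O)OC | intermediate
6 | methyl (R)-2-oxo-1-(3-oxopropyl)cyclopent-3-ene-1-carboxylate | O=C1C=CC[C@@]1(CCC=O)C(=O)OC | intermediate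
7 | methyl (1R,5R)-4,7-dioxobicyclo[3.2.1]octane-1-carboxylate | C1C(=O)[C@]2(C(=O)OC)C[C@H]1C(=O)CC2 | intermediate
8 | methyl (1S,5R)-4,7-dioxobicyclo[3.2.1]oct-2-ene-1-carboxylate | C1C(=O)[C@]2(C(=O)OC)C[C@H]1C(=O)C=C2 | intermediate
9 | allyltrimethylsilane | C=CC[Si](C)(C)C | starting material
10 | methyl (1S,2R,5R)-2-allyl-4,7-dioxobicyclo[3.2.1]octane-1-carboxylate | C1C(=O)[C@]2(C(=O)OC)C[C@H]1C(=O)C[C@H]2CC=C | intermediate
11 | C12 tosylhydrazone of 10 | C1C(=O)[C@]2(C(=O)OC)C[C@H]1C(=NNS(=O)(=O)c1ccc(C)cc1)C[C@H]2CC=C | intermediate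
12 | N-(catecholboryl) tosylhydrazide at C12 (C12 epimers) | C1C(=O)[C@]2(C(=O)OC)C[C@H]1C(N(NS(=O)(=O)c1ccc(C)cc1)B1Oc3ccccc3O1)C[C@H]2CC=C | intermediate
13 | methyl (1S,2S,5R)-2-allyl-7-oxobicyclo[3.2.1]octane-1-carboxylate | C1C(=O)[C@]2(C(=O)OC)C[C@H]1CC[C@H]2CC=C | intermediate
14 | secondary ozonide (1,2,4-trioxolane) of 13 | C1C(=O)[C@]2(C(=O)OC)C[C@H]1CC[C@H]2CC1OCOO1 | intermediate
15 | methyl (1S,2S,5R)-7-oxo-2-(2-oxoethyl)bicyclo[3.2.1]octane-1-carboxylate | C1C(=O)[C@]2(C(=O)OC)C[C@H]1CC[C@H]2CC=O | intermediate
16 | methyl (1S,2S,5R)-7-oxo-2-(3-oxoprop-1-en-2-yl)bicyclo[3.2.1]octane-1-carboxylate | C1C(=O)[C@]2(C(=O)OC)C[C@H]1CC[C@H]2C(=C)C=O | intermediate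
17 | (E)-3-methylpent-2-en-4-yn-1-ol | C#C/C(C)=C/CO | starting material
18 | (E)-3-methylpent-2-en-4-yn-1-yl 4-methoxybenzyl ether | C#C/C(C)=C/COCc1ccc(OC)cc1 | intermediate
19 | (E)-5-(4-methoxybenzyloxy)-3-methylpent-3-en-2-one | CC(=O)/C(C)=C/COCc1ccc(OC)cc1 | intermediate
20 | tert-butyl{[(E)-5-(4-methoxybenzyloxy)-3-methylpenta-1,3-dien-2-yl]oxy}dimethylsilane | C=C(O[Si](C)(C)C(C)(C)C)/C(C)=C/COCc1ccc(OC)cc1 | intermediate
21 | Diels–Alder adduct (ring A closed, C10-CHO, C3-OTBS enol ether, C5-CH2OPMB cis to CHO) | C1C(=O)[C@]2(C(=O)OC)C[C@H]1CC[C@H]2[C@@]1(CCC(O[Si](C)(C)C(C)(C)C)=C(C)[C@H]1COCc1ccc(OC)cc1)C=O | intermediate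
22 | C20 hydroxy ester | C1C(=O)[C@]2(C(=O)OC)C[C@H]1CC[C@H]2[C@@]1(CCC(O[Si](C)(C)C(C)(C)C)=C(C)[C@H]1COCc1ccc(OC)cc1)CO | intermediate
23 | spiro-δ-lactone silyl enol ether | C1C(=O)[C@]23C[C@H]1CC[C@H]2[C@@]1(CCC(O[Si](C)(C)C(C)(C)C)=C(C)[C@H]1COCc1ccc(OC)cc1)COC3=O | intermediate
24 | C3 enol triflate | C1C(=O)[C@]23C[C@H]1CC[C@H]2[C@@]1(CCC(OS(=O)(=O)C(F)(F)F)=C(C)[C@H]1COCc1ccc(OC)cc1)COC3=O | intermediate
25 | C3=C4 alkene spiro-lactone | C1C(=O)[C@]23C[C@H]1CC[C@H]2[C@@]1(CCC=C(C)[C@H]1COCc1ccc(OC)cc1)COC3=O | intermediate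
26 | C16 dimethylaminomethyl ketone (C16 epimers) | CN(C)CC1C(=O)[C@]23C[C@H]1CC[C@H]2[C@@]1(CCC=C(C)[C@H]1COCc1ccc(OC)cc1)COC3=O | intermediate
27 | trimethylammonium iodide of 26 | C[N+](C)(C)CC1C(=O)[C@]23C[C@H]1CC[C@H]2[C@@]1(CCC=C(C)[C@H]1COCc1ccc(OC)cc1)COC3=O.[I-] | intermediate
28 | C16 exo-methylene C15 enone | C=C1C(=O)[C@]23C[C@H]1CC[C@H]2[C@@]1(CCC=C(C)[C@H]1COCc1ccc(OC)cc1)COC3=O | intermediate
29 | C3,C4-epoxide (oxygen anti to C20) | C=C1C(=O)[C@]23C[C@H]1CC[C@H]2[C@@]1(CC[C@@H]4O[C@]4(C)[C@H]1COCc1ccc(OC)cc1)COC3=O | intermediate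
30 | C3-OH / C4-OAc PMB ether | C=C1C(=O)[C@]23C[C@H]1CC[C@H]2[C@@]1(CC[C@H](O)[C@@](C)(OC(C)=O)[C@H]1COCc1ccc(OC)cc1)COC3=O | intermediate
31 | C6 primary alcohol | C=C1C(=O)[C@]23C[C@H]1CC[C@H]2[C@@]1(CC[C@H](O)[C@@](C)(OC(C)=O)[C@H]1CO)COC3=O | intermediate
32 | CNP0199571.1 | C=C1C(=O)[C@]23C[C@H]1CC[C@H]2[C@@]1(CC[C@H](O)[C@@](C)(OC(C)=O)[C@H]1C=O)COC3=O | target

Total steps: 21. Longest linear sequence: 18 steps (steps 1–9 and 13–21); steps 10–12 run in parallel.

Steps most likely to fail

**Step 13.**
- What may go wrong: the hindered enal may compete poorly with the keto ester carbonyls for the boron cation. The diene may be protodesilylated before it reacts. π-Facial selectivity may erode if the catalyst pocket and the C9 substituent oppose each other.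
- The fallback makes the same two bonds one at a time and sets out from 16 and 20.
- With catalytic Tf2NH alone (silyl triflimide catalysis, CH2Cl2, −78 °C), a Mukaiyama–Michael addition joins C2 to C1 with silyl transfer to the formyl oxygen. This gives the open-chain enone formyl enol silane F1, which is isolated.
- Warming F1 with the same catalyst closes C10 onto C5 in an intramolecular Mukaiyama–Michael reaction through a chair-like array with the C6 arm equatorial. The silyl group passes back to the C3 oxygen.
- The C10 face is then decided intramolecularly by C9, and the sequence comes back at 21.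

**Step 19.**
- What may go wrong: ionisation at C4 may outrun capture by acetate on the face crowded by C20. Proton loss or a hydride shift from C3 would then take over from substitution.
- The fallback sets out from 29 and separates the opening from the acylation.
- Aqueous HClO4 in THF delivers the smaller nucleophile water at C4 to give the trans-diaxial diol F2.
- TESOTf/2,6-lutidine silylates only the secondary C3 hydroxyl to give the silyl ether F3.
- Ac2O, DMAP and Et3N with warming acetylate the tertiary C4 hydroxyl to give the acetate F4.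
- HF·pyridine removes the silyl group, and the route is rejoined at 30.

**Step 3.**
- What may go wrong: the acyl anion equivalent may be drained into reversible addition to the C15 carbonyl or into aldehyde self-condensation before it reaches C13 across the ring.
- The fallback sets out from 6 and uses a radical closure instead.
- SmI2 in THF–t-BuOH at −78 °C couples the C12 ketyl with the enone β-carbon to give the bicyclic hydroxy ketone F5.
- Excess IBX in DMSO at 75 °C then oxidises the alcohol and dehydrogenates C9–C11 in one operation, so the route is rejoined at 8.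

Further compounds
F1 | step 13 | open-chain Mukaiyama–Michael adduct (C1–C2 made; C20 enol TBS ether; C3 enone) | C1C(=O)[C@]2(C(=O)OC)C[C@H]1CC[C@H]2C(=CO[Si](C)(C)C(C)(C)C)CCC(=O)/C(C)=C/COCc1ccc(OC)cc1
F2 | step 19 | C3,C4 trans-diaxial diol PMB ether | C=C1C(=O)[C@]23C[C@H]1CC[C@H]2[C@@]1(CC[C@H](O)[C@@](C)(O)[C@H]1COCc1ccc(OC)cc1)COC3=O
F3 | step 19 | C3-O-TES ether of F2 | C=C1C(=O)[C@]23C[C@H]1CC[C@H]2[C@@]1(CC[C@H](O[Si](CC)(CC)CC)[C@@](C)(O)[C@H]1COCc1ccc(OC)cc1)COC3=O
F4 | step 19 | C3-O-TES C4-acetate | C=C1C(=O)[C@]23C[C@H]1CC[C@H]2[C@@]1(CC[C@H](O[Si](CC)(CC)CC)[C@@](C)(OC(C)=O)[C@H]1COCc1ccc(OC)cc1)COC3=O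
F5 | step 3 | methyl 4-hydroxy-7-oxobicyclo[3.2.1]octane-1-carboxylate (C12 epimers) | C1C(=O)[C@]2(C(=O)OC)C[C@H]1C(O)CC2
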